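**Plan**

- Retrosynthetic cuts: (1) the octanoate C–O bond and the two benzyl-type protecting groups; (2) the C–H bond of the secondary carbinol, back to a 2-hydroxy-2-phenylcyclopentanone; (3) in one operation, the ring bond CH(O)–C(OH)Ph and the ring bond between the amino acid carbon and its CH2 neighbour, which leaves a formylglycine ester and phenyl vinyl ketone.
- Enabling feature: in the cyclopentane the oxygenated CH lies between the N/CO2H-bearing quaternary carbon and the PhC(OH) carbon. As a formyl group this carbon first acidifies the glycine C–H (Michael donor toward the enone CH2) and then, with its polarity reversed by a carbene, acts as an acyl anion placed 1,5 to the aryl ketone.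
- Forward order: C-formylation of N-Cbz-glycine benzyl ester; a one-flask Michael addition/crossed benzoin closes the only carbocycle as an α-ketol; directed reduction; O-octanoylation; hydrogenolysis.
- Stereochemistry: the quaternary centre comes from a chiral cinchona base in the conjugate addition; the tertiary carbinol from substrate control in the ring closure (OH cis to NHCbz); the secondary carbinol from hydroxyl-directed hydride delivery (trans-diol).

Key step: step 3

Remark: the formyl ester 3 exists largely as its hydrogen-bonded enol; it is drawn as the aldehyde tautomer, whose α-carbon is configurationally labile, so no descriptor is given.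

Remark: the sense of induction of the cinchona base in step 3 is not asserted; of the pseudoenantiomeric quinine- and quinidine-derived bases, the one that gives the configuration drawn is used.

**Route**

Step 1
Reactants: 1 benzyl N-(benzyloxycarbonyl)glycinate
Product: 3 benzyl 2-(benzyloxycarbonylamino)-3-oxopropanoate, via enamino ester 2 (not isolated)
Conditions: t-BuOCH(NMe2)2 (1.5 equiv), toluene, 90 °C; evaporate; then 1 M aq HCl, THF, 23 °C
Reagents that add atoms: tert-butoxybis(dimethylamino)methane, CN(C)C(OC(C)(C)C)N(C)C; water, O
Why: Aminal ester condensation at the activated glycine methylene (C-formylation at the enamine level) gives the dimethylaminomethylene ester, and acid hydrolysis of this vinylogous carbamate should release the formyl ester as its enol without touching the benzyl ester or the Cbz group; no stereocentre is involved.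

Step 2
Reactants: 4 3-chloro-1-phenylpropan-1-one
Product: 5 1-phenylprop-2-en-1-one (phenyl vinyl ketone)
Conditions: Et3N (1.2 equiv), CH2Cl2, 23 °C; wash with 0.5 M HCl, dry, use at once
Reagents that add atoms: none
Why: E1cB dehydrochlorination of the β-chloro ketone should give the enone, which is made fresh because it polymerises on storage and is washed free of amine so that no achiral base enters step 3.

Step 3
Reactants: 3 benzyl 2-(benzyloxycarbonylamino)-3-oxopropanoate (1.05 equiv), 5 1-phenylprop-2-en-1-one
Product: 7 benzyl (1S,3S)-1-(benzyloxycarbonylamino)-3-hydroxy-2-oxo-3-phenylcyclopentane-1-carboxylate, via formyl ester 6 (not isolated)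
Conditions: O-benzylcupreine or O-benzylcupreidine [each a 9-(benzyloxy)cinchonan-6'-ol] (10 mol %, whichever pseudoenantiomer delivers (S)-6), CH2Cl2, −20 °C; then, same flask, 2-(pentafluorophenyl)-6,7-dihydro-5H-pyrrolo[2,1-c][1,2,4]triazol-2-ium tetrafluoroborate (10 mol %), i-Pr2NEt (20 mol %), 23 °C
Reagents that add atoms: none
Why: Proposed new method: the quinuclidine nitrogen of the cinchona base deprotonates the acidic enol 3 and the hydrogen-bonded ammonium enolate adds through carbon to the enone 5 (activated by the 6'-hydroxyl) to give the non-enolisable formyl ester 6, after which the triazolylidene freed in the second stage adds to the formyl group, the resulting hydroxy-enamine (an acyl anion equivalent, the aldehyde carbon with reversed polarity) attacks the 1,5-related aryl ketone and the carbene is expelled from the adduct to give ketol 7. The closest known reaction types are the amine/carbene relay Michael–crossed benzoin cascades that turn 1,3-dicarbonyl donors into 2-hydroxycyclopentanones, the cinchona-catalysed conjugate addition of 2-substituted 1,3-dicarbonyl compounds to vinyl ketones and the carbene-catalysed intramolecular crossed benzoin of keto aldehydes, and what is new is a formylglycine donor that brings the aldehyde with it, so that the acyl anion carbon is the one attached to the freshly made quaternary centre. The cyclopentane closes in the 5-exo-trig mode, the acyl anion carbon attacking the ketone carbon while the C=O bond stays outside the ring. The quaternary amino acid centre (S) is set by the chiral base in the conjugate addition and cannot epimerise afterwards, and the tertiary carbinol (S) is set by the substrate in the ring closure, where the carbamate N–H should hydrogen-bond to the ketone oxygen so that hydroxyl and NHCbz end up cis and phenyl and ester cis, the reversibility of the benzoin addition letting this hydrogen-bonded isomer accumulate. The step needs C- over O-alkylation of the enolate (secured by the soft enone acceptor), conjugate addition before carbene chemistry (secured by adding the triazolium salt only once 5 is consumed, which also keeps the carbene away from the polymerisable enone and excludes a racemic base-mediated background addition) and crossed over homo-benzoin coupling (secured by intramolecularity and by the α-quaternary aldehyde, which does not dimerise).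

Step 4
Reactants: 7 benzyl (1S,3S)-1-(benzyloxycarbonylamino)-3-hydroxy-2-oxo-3-phenylcyclopentane-1-carboxylate
Product: 8 benzyl (1S,2R,3S)-1-(benzyloxycarbonylamino)-2,3-dihydroxy-3-phenylcyclopentane-1-carboxylate
Conditions: Me4NBH(OAc)3 (4 equiv), MeCN–AcOH (1:1), −20 to 0 °C
Reagents that add atoms: none
Why: Hydroxyl-directed triacetoxyborohydride reduction (Saksena–Evans type): ligand exchange of the tertiary hydroxyl on boron should deliver hydride to the carbonyl face syn to that hydroxyl, which is also the face remote from phenyl and the benzyl ester, so the new secondary hydroxyl is trans to the tertiary one (2R), and the acidic medium avoids retro-Claisen opening of the non-enolisable β-keto ester.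

Step 5
Reactants: 8 benzyl (1S,2R,3S)-1-(benzyloxycarbonylamino)-2,3-dihydroxy-3-phenylcyclopentane-1-carboxylate
Product: 9 benzyl (1S,2R,3S)-1-(benzyloxycarbonylamino)-3-hydroxy-2-(octanoyloxy)-3-phenylcyclopentane-1-carboxylate
Conditions: n-C7H15COCl (1.5 equiv), pyridine, DMAP (0.2 equiv), CH2Cl2, 0 to 23 °C
Reagents that add atoms: octanoyl chloride, CCCCCCCC(=O)Cl
Why: DMAP-catalysed O-acylation through the N-acylpyridinium ion should be selective for the secondary hydroxyl over the tertiary benzylic hydroxyl and the carbamate N–H, and the trans arrangement of the two oxygens on the five-membered ring prevents acyl migration.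

Step 6
Reactants: 9 benzyl (1S,2R,3S)-1-(benzyloxycarbonylamino)-3-hydroxy-2-(octanoyloxy)-3-phenylcyclopentane-1-carboxylate
Product: 10 Fusarilin A, (1S,2R,3S)-1-amino-3-hydroxy-2-(octanoyloxy)-3-phenylcyclopentane-1-carboxylic acid
Conditions: H2 (1 atm), 10% Pd/C, EtOAc–MeOH, 23 °C
Reagents that add atoms: none
Why: Neutral hydrogenolysis should cleave the benzyl ester and the benzyl carbamate (with loss of CO2 from the carbamic acid) while the octanoate and the tertiary benzylic alcohol, which needs acid or forcing conditions for cleavage, stay intact, and the trans relationship of amine and acyloxy group on the ring disfavours O-to-N acyl shift in the zwitterion.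

**Compound list**

1 | benzyl N-(benzyloxycarbonyl)glycinate | O=C(OCc1ccccc1)CNC(=O)OCc1ccccc1 | starting material
2 | benzyl (Z)-2-(benzyloxycarbonylamino)-3-(dimethylamino)prop-2-enoate (not isolated) | CN(C)/C=C(\NC(=O)OCc1ccccc1)C(=O)OCc1ccccc1 | intermediate
3 | benzyl 2-(benzyloxycarbonylamino)-3-oxopropanoate (mainly the enol, benzyl 2-(benzyloxycarbonylamino)-3-hydroxyprop-2-enoate; aldehyde tautomer drawn) | O=CC(NC(=O)OCc1ccccc1)C(=O)OCc1ccccc1 | intermediate
4 | 3-chloro-1-phenylpropan-1-one | O=C(CCCl)c1ccccc1 | starting material
5 | 1-phenylprop-2-en-1-one (phenyl vinyl ketone) | C=CC(=O)c1ccccc1 | intermediate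
6 | benzyl (S)-2-(benzyloxycarbonylamino)-2-formyl-5-oxo-5-phenylpentanoate (not isolated) | O=C[C@](NC(=O)OCc1ccccc1)(C(=O)OCc1ccccc1)CCC(=O)c1ccccc1 | intermediate
7 | benzyl (1S,3S)-1-(benzyloxycarbonylamino)-3-hydroxy-2-oxo-3-phenylcyclopentane-1-carboxylate (hydroxyl cis to NHCbz, phenyl cis to the ester) | O=C1[C@](NC(=O)OCc2ccccc2)(C(=O)OCc2ccccc2)CC[C@]1(O)c1ccccc1 | intermediate
8 | benzyl (1S,2R,3S)-1-(benzyloxycarbonylamino)-2,3-dihydroxy-3-phenylcyclopentane-1-carboxylate (trans-diol, secondary hydroxyl cis to phenyl and ester) | O[C@@H]1[C@](NC(=O)OCc2ccccc2)(C(=O)OCc2ccccc2)CC[C@]1(O)c1ccccc1 | intermediate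
9 | benzyl (1S,2R,3S)-1-(benzyloxycarbonylamino)-3-hydroxy-2-(octanoyloxy)-3-phenylcyclopentane-1-carboxylate | CCCCCCCC(=O)O[C@@H]1[C@](NC(=O)OCc2ccccc2)(C(=O)OCc2ccccc2)CC[C@]1(O)c1ccccc1 | intermediate
10 | Fusarilin A, (1S,2R,3S)-1-amino-3-hydroxy-2-(octanoyloxy)-3-phenylcyclopentane-1-carboxylic acid (octanoyloxy trans to the amino group and to the tertiary hydroxyl, cis to carboxyl and phenyl) | CCCCCCCC(=O)O[C@@H]1[C@](N)(C(=O)O)CC[C@]1(O)c1ccccc1 | target

**Step count**

Total steps: 6. Longest linear sequence: 5 steps (steps 1, 3, 4, 5 and 6, from compound 1); step 2 is a one-step side branch.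

**Steps most likely to fail**

1. Step 3 (bears the label).
   - What may go wrong: low enantio-induction in the conjugate addition with this enol donor (a loosely organised ion pair); loss of the formyl group by retro-Claisen fragmentation when the carbene adds to the non-enolisable, doubly activated aldehyde; poor facial selectivity in the attack on the ketone.
   - Fallback (known chemistry only): it sets out from 3 and 5 and comes back at 7. Triethylamine-catalysed Michael addition (CH2Cl2, 0 °C) should give the racemic aldehyde benzyl 2-(benzyloxycarbonylamino)-2-formyl-5-oxo-5-phenylpentanoate F1, which is isolated. SmI2 (2.2 equiv, THF, t-BuOH, −78 °C) should then close the ring by ketyl–carbonyl pinacol coupling, without any nucleophile at the formyl group, to the racemic cis-diol benzyl (1S*,2S*,3S*)-1-(benzyloxycarbonylamino)-2,3-dihydroxy-3-phenylcyclopentane-1-carboxylate F2; any diastereomer at the tertiary carbinol is removed on silica. Parikh–Doering oxidation of the secondary hydroxyl (SO3·pyridine, DMSO, i-Pr2NEt, 0 °C) should give the racemic ketol. Preparative chromatography on a chiral stationary phase then separates 7 from its mirror image, benzyl (1R,3R)-1-(benzyloxycarbonylamino)-3-hydroxy-2-oxo-3-phenylcyclopentane-1-carboxylate F3.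

2. Step 5.
   - What may go wrong: slow acyl transfer to a secondary carbinol that is flanked by two fully substituted carbons and lies syn to phenyl and the benzyl ester; forcing conditions would invite attack of the tertiary hydroxyl on the carbamate carbonyl.
   - Fallback: it sets out from 8 and comes back at 10, with the order of the last two events reversed. Hydrogenolysis of 8 (H2, 10% Pd/C, MeOH) should give the free amino acid diol (1S,2R,3S)-1-amino-2,3-dihydroxy-3-phenylcyclopentane-1-carboxylic acid F4, now without the two bulky benzyl-type groups. Chemoselective O-acylation under acidic conditions (octanoyl chloride in CF3CO2H, 0 °C), in which the protonated amine is protected and the secondary hydroxyl is the most accessible nucleophile, should then give 10 directly.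

3. Step 4.
   - What may go wrong: failure of ligand exchange at the hindered tertiary hydroxyl, so that no hydride is delivered to a carbonyl flanked by two quaternary carbons.
   - Fallback: it sets out from 7 and comes back at 8, and replaces internal delivery by an external hydride under chelation and steric approach control. Zn(BH4)2 in Et2O at −20 °C (neutral, so that retro-Claisen ring opening is not provoked) should attack the zinc chelate of the ketol from the face anti to phenyl and the benzyl ester and give the same trans-diol 8. This fallback passes through no new compound, F0.

Further compounds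
F1 | step 3 | benzyl 2-(benzyloxycarbonylamino)-2-formyl-5-oxo-5-phenylpentanoate (racemic) | O=CC(NC(=O)OCc1ccccc1)(C(=O)OCc1ccccc1)CCC(=O)c1ccccc1
F2 | step 3 | benzyl (1S*,2S*,3S*)-1-(benzyloxycarbonylamino)-2,3-dihydroxy-3-phenylcyclopentane-1-carboxylate (racemic cis-diol, one enantiomer drawn) | O[C@H]1[C@](NC(=O)OCc2ccccc2)(C(=O)OCc2ccccc2)CC[C@]1(O)c1ccccc1
F3 | step 3 | benzyl (1R,3R)-1-(benzyloxycarbonylamino)-3-hydroxy-2-oxo-3-phenylcyclopentane-1-carboxylate (mirror image of 7) | O=C1[C@@](NC(=O)OCc2ccccc2)(C(=O)OCc2ccccc2)CC[C@@]1(O)c1ccccc1
F4 | step 5 | (1S,2R,3S)-1-amino-2,3-dihydroxy-3-phenylcyclopentane-1-carboxylic acid | O[C@@H]1[C@](N)(C(=O)O)CC[C@]1(O)c1ccccc1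
F0 | step 4 | none | none
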